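**Retrosynthetic overview**
- Target ⇐ C7 exocyclic methylene (dihydroxylation) ⇐ ring B closed last by a 6-endo vinyl-radical cyclisation that forms C6–C7 and sets C5 by H-atom transfer.
- Radical precursor ⇐ all-cis cyclohexene: CHO → 3-hydroxypropanoyl, acetyl → isopropenyl, silyl enol ether → α-ketol (Rubottom).
- Ring A is formed first by a catalytic enantioselective Diels–Alder reaction of a 2-silyloxy diene with (Z)-2-methyl-4-oxopent-2-enal (C3–C4 and C4a–C8a bonds, four contiguous stereocentres).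
- Diene ⇐ (R)-2-methylbutanal + 3-bromobutan-2-one + 2,3-dibromopropene; dienophile ⇐ 2,4-dimethylfuran.

Locants in the text are those of the target core, octahydronaphthalen-1(2H)-one: C1 ketone, C2 carbinol, C3 sec-butyl, C4 quaternary, C4a/C8a ring fusion, C5 methyl, C7 diol carbon.

Assumption: (R)-2-methylbutanal of high ee is bought (or freshly made from commercial (R)-2-methylbutan-1-ol), and the step 6 catalyst is used as whichever enantiomer exposes the C2-Si face of the enal (both diphenylprolinol antipodes are sold).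

**Step 1**
Reactants: 1 3-bromobutan-2-one
Product: 3 3-(triphenyl-λ5-phosphanylidene)butan-2-one, via phosphonium bromide 2 (not isolated)
Conditions: PPh3, PhMe, 50 °C; then NaOH (aq), CH2Cl2, rt
Reagents that add atoms: triphenylphosphine, c1ccc(cc1)P(c1ccccc1)c1ccccc1
Why: SN2 alkylation of PPh3 by the α-bromo ketone and deprotonation of the salt give the acyl-stabilised Wittig ylide; no stereocentre is involved.

**Step 2**
Reactants: 4 (2R)-2-methylbutanal; 3 3-(triphenyl-λ5-phosphanylidene)butan-2-one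
Product: 5 (3E,5R)-3,5-dimethylhept-3-en-2-one
Conditions: PhMe, 80 °C (sealed tube)
Reagents that add atoms: none
Why: Wittig reaction of a stabilised, weakly basic ylide gives the E trisubstituted enone and leaves the α-stereocentre of the aldehyde (the future sec-butyl centre) untouched.

**Step 3**
Reactants: 5 (3E,5R)-3,5-dimethylhept-3-en-2-one; 6 2,3-dibromoprop-1-ene
Product: 8 (6E,8R)-2-bromo-6,8-dimethyldeca-1,6-dien-5-one, via lithium enolate 7 (not isolated)
Conditions: LiN(iPr)2, THF, −78 °C; then 6, −78 → −30 °C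
Reagents that add atoms: none
Why: Kinetic α'-deprotonation of the methyl ketone and SN2 enolate alkylation by the allylic bromide install the 2-bromoallyl group that later serves as vinyl-radical precursor (no new stereocentre).

**Step 4**
Reactants: 8 (6E,8R)-2-bromo-6,8-dimethyldeca-1,6-dien-5-one
Product: 10 {[(4Z,6E,8R)-2-bromo-6,8-dimethyldeca-1,4,6-trien-5-yl]oxy}tri(propan-2-yl)silane, via lithium Z-enolate 9 (not isolated)
Conditions: LiN(iPr)2, THF/DMPU, −78 °C; iPr3SiOTf, −78 → 0 °C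
Reagents that add atoms: tri(propan-2-yl)silyl trifluoromethanesulfonate, CC(C)[Si](C(C)C)(C(C)C)OS(=O)(=O)C(F)(F)F
Why: Kinetic enolisation at the only CH2 next to the carbonyl and O-silylation (silyl enol ether formation) give the cross-conjugated 2-silyloxy diene, the alkenyl ketone and DMPU favouring the Z(O)-enolate so that the CH2 chain sits "outside" in the s-cis diene.

**Step 5**
Reactants: 11 2,4-dimethylfuran
Product: 13 (2Z)-2-methyl-4-oxopent-2-enal, via furan epoxide 12 (not isolated)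
Conditions: dimethyldioxirane (acetone solution), CH2Cl2, −40 → 0 °C; concentrate cold, use at once
Reagents that add atoms: dimethyldioxirane, CC1(C)OO1
Why: Oxidative furan ring opening (dioxirane epoxidation, then electrocyclic opening of the epoxide) unmasks the enedicarbonyl with the Z geometry imposed by the ring.

**Step 6**
Reactants: 10 {[(4Z,6E,8R)-2-bromo-6,8-dimethyldeca-1,4,6-trien-5-yl]oxy}tri(propan-2-yl)silane; 13 (2Z)-2-methyl-4-oxopent-2-enal
Product: 14 (1S,2S,5S,6R)-6-acetyl-5-(2-bromoprop-2-en-1-yl)-2-[(2R)-butan-2-yl]-1,3-dimethyl-4-{[tri(propan-2-yl)silyl]oxy}cyclohex-3-ene-1-carbaldehyde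
Conditions: Corey oxazaborolidinium salt [C24H25BNO][N(SO2CF3)2] (N-protonated B-(2-methylphenyl) oxazaborolidine of α,α-diphenylprolinol, 20 mol%), CH2Cl2, −78 → −40 °C
Reagents that add atoms: none
Why: Catalytic enantioselective Diels–Alder reaction in which the formyl-bound chiral Lewis acid makes C3 of 13 the electrophilic terminus that joins the nucleophilic CH terminus of the silyloxy diene (C4a–C8a and C3–C4 bonds), the endo transition state of the Z dienophile with the two "outside" diene substituents gives the all-cis array at C3, C4, C4a and C8a, and the catalyst (not the remote sec-butyl centre) shields the C2-Re face of 13 so that these centres form in the absolute sense required.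

**Step 7**
Reactants: 14 (1S,2S,5S,6R)-6-acetyl-5-(2-bromoprop-2-en-1-yl)-2-[(2R)-butan-2-yl]-1,3-dimethyl-4-{[tri(propan-2-yl)silyl]oxy}cyclohex-3-ene-1-carbaldehyde
Product: 16 1,1'-{(1S,2R,3S,6S)-3-(2-bromoprop-2-en-1-yl)-6-[(2R)-butan-2-yl]-1,5-dimethyl-4-{[tri(propan-2-yl)silyl]oxy}cyclohex-4-ene-1,2-diyl}di(ethan-1-one), via trimethylsilyl ketone 15 (not isolated)
Conditions: Me3SiCHN2, MgBr2·OEt2, CH2Cl2, −20 → 0 °C; then MeOH, SiO2, rt
Reagents that add atoms: (trimethylsilyl)diazomethane, C[Si](C)(C)C=[N+]=[N-]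
Why: Diazoalkane homologation of the aldehyde (addition to the activated formyl group, loss of N2 with 1,2-hydride shift, then protodesilylation) turns the neopentylic CHO into a methyl ketone under non-basic conditions, so the epimerisable C4a–H next to the acetyl group is not touched.

**Step 8**
Reactants: 16 1,1'-{(1S,2R,3S,6S)-3-(2-bromoprop-2-en-1-yl)-6-[(2R)-butan-2-yl]-1,5-dimethyl-4-{[tri(propan-2-yl)silyl]oxy}cyclohex-4-ene-1,2-diyl}di(ethan-1-one)
Product: 17 1-{(1R,2S,5S,6S)-5-(2-bromoprop-2-en-1-yl)-2-[(2R)-butan-2-yl]-1,3-dimethyl-6-(prop-1-en-2-yl)-4-{[tri(propan-2-yl)silyl]oxy}cyclohex-3-en-1-yl}ethan-1-one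
Conditions: Zn, CH2Br2, TiCl4, THF/CH2Cl2, 0 °C → rt
Reagents that add atoms: dibromomethane, BrCBr
Why: Lombardo–Takai methylenation is non-basic (no epimerisation at C4a) and discriminates the two methyl ketones sterically, reacting at the acetyl group on the tertiary C4a and not at the one on the quaternary C4.

**Step 9**
Reactants: 17 1-{(1R,2S,5S,6S)-5-(2-bromoprop-2-en-1-yl)-2-[(2R)-butan-2-yl]-1,3-dimethyl-6-(prop-1-en-2-yl)-4-{[tri(propan-2-yl)silyl]oxy}cyclohex-3-en-1-yl}ethan-1-one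
Product: 19 1-{(1R,2S,5S,6S)-5-(2-bromoprop-2-en-1-yl)-2-[(2R)-butan-2-yl]-1,3-dimethyl-6-(prop-1-en-2-yl)-4-{[tri(propan-2-yl)silyl]oxy}cyclohex-3-en-1-yl}-3-hydroxypropan-1-one, via lithium enolate 18 (not isolated)
Conditions: LiN(iPr)2, THF, −78 °C; CH2O (g, from paraformaldehyde), −78 °C; AcOH
Reagents that add atoms: formaldehyde, C=O
Why: Aldol addition of the lithium enolate (one enolisable position only, C4 being quaternary) to monomeric formaldehyde gives the 3-hydroxypropanoyl chain.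

**Step 10**
Reactants: 19 1-{(1R,2S,5S,6S)-5-(2-bromoprop-2-en-1-yl)-2-[(2R)-butan-2-yl]-1,3-dimethyl-6-(prop-1-en-2-yl)-4-{[tri(propan-2-yl)silyl]oxy}cyclohex-3-en-1-yl}-3-hydroxypropan-1-one
Product: 21 (2S,3R,4R,5S,6S)-6-(2-bromoprop-2-en-1-yl)-3-[(2R)-butan-2-yl]-2-hydroxy-4-(3-hydroxypropanoyl)-2,4-dimethyl-5-(prop-1-en-2-yl)cyclohexan-1-one, via silyloxy epoxide 20 (not isolated)
Conditions: dimethyldioxirane (1.05 equiv), acetone/CH2Cl2, −78 → −30 °C; then HF·pyridine, THF, 0 °C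
Reagents that add atoms: dimethyldioxirane, CC1(C)OO1
Why: Rubottom oxidation in which the dioxirane epoxidises the tetrasubstituted silyl enol ether (far faster than the isopropenyl group) on the face opposite the flanking sec-butyl and bromoallyl groups, and HF opens the silyloxy epoxide to the C1 ketone with the C2 hydroxyl trans to the C3 sec-butyl group.

**Step 11**
Reactants: 21 (2S,3R,4R,5S,6S)-6-(2-bromoprop-2-en-1-yl)-3-[(2R)-butan-2-yl]-2-hydroxy-4-(3-hydroxypropanoyl)-2,4-dimethyl-5-(prop-1-en-2-yl)cyclohexan-1-one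
Product: 22 (2S,3R,4R,4aR,5R,8aS)-3-[(2R)-butan-2-yl]-2-hydroxy-4-(3-hydroxypropanoyl)-2,4,5-trimethyl-7-methylideneoctahydronaphthalen-1(2H)-one
Conditions: Bu3SnH (syringe pump, 8 h), AIBN (cat.), PhH (0.005 M), 80 °C
Reagents that add atoms: none
Why: Stork-type vinyl radical cyclisation in which Bu3Sn• abstracts bromine, the sp2 radical at C7 adds 6-endo to the CH2 terminus of the cis-disposed isopropenyl group (any 5-exo adduct ring-expands to the same tertiary radical by a cyclopropylcarbinyl shift at low stannane concentration), closing ring B through C6–C7 with the exocyclic methylene in place, and the tertiary C5 radical takes H from Bu3SnH on the convex face (syn to H-4a and H-8a, anti to quaternary C4), which puts the C5 methyl cis to C4.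

**Step 12**
Reactants: 22 (2S,3R,4R,4aR,5R,8aS)-3-[(2R)-butan-2-yl]-2-hydroxy-4-(3-hydroxypropanoyl)-2,4,5-trimethyl-7-methylideneoctahydronaphthalen-1(2H)-one
Product: 23 (2S,3R,4R,4aR,5R,7R,8aS)-3-[(2R)-butan-2-yl]-2,7-dihydroxy-7-(hydroxymethyl)-4-(3-hydroxypropanoyl)-2,4,5-trimethyloctahydronaphthalen-1(2H)-one
Conditions: OsO4 (2 mol%), N-methylmorpholine N-oxide, acetone/H2O 4:1, 0 °C → rt
Reagents that add atoms: N-methylmorpholine N-oxide, C[N+]1([O-])CCOCC1; water, O
Why: Upjohn dihydroxylation of the only remaining alkene, with OsO4 expected to add from the convex face, anti to the C5 methyl and the C8a–C1 bond that screen the concave face, placing the tertiary C7 hydroxyl on the α face and the CH2OH on the β face.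

**Compound list**
1 | 3-bromobutan-2-one (racemic) | CC(Br)C(C)=O | starting material
2 | (3-oxobutan-2-yl)triphenylphosphonium bromide | CC(C(C)=O)[P+](c1ccccc1)(c1ccccc1)c1ccccc1.[Br-] | intermediate
3 | 3-(triphenyl-λ5-phosphanylidene)butan-2-one | CC(=O)C(C)=P(c1ccccc1)(c1ccccc1)c1ccccc1 | intermediate
4 | (2R)-2-methylbutanal | CC[C@@H](C)C=O | starting material
5 | (3E,5R)-3,5-dimethylhept-3-en-2-one | CC[C@@H](C)/C=C(\C)C(C)=O | intermediate
6 | 2,3-dibromoprop-1-ene | C=C(Br)CBr | starting material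
7 | lithium (3E,5R)-3,5-dimethylhepta-1,3-dien-2-olate | CC[C@@H](C)/C=C(\C)C(=C)[O-].[Li+] | intermediate
8 | (6E,8R)-2-bromo-6,8-dimethyldeca-1,6-dien-5-one | CC[C@@H](C)/C=C(\C)C(=O)CCC(Br)=C | intermediate
9 | lithium (4Z,6E,8R)-2-bromo-6,8-dimethyldeca-1,4,6-trien-5-olate | CC[C@@H](C)/C=C(\C)/C([O-])=C/CC(Br)=C.[Li+] | intermediate
10 | {[(4Z,6E,8R)-2-bromo-6,8-dimethyldeca-1,4,6-trien-5-yl]oxy}tri(propan-2-yl)silane | CC[C@@H](C)/C=C(\C)/C(O[Si](C(C)C)(C(C)C)C(C)C)=C/CC(Br)=C | intermediate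
11 | 2,4-dimethylfuran | Cc1cc(C)co1 | starting material
12 | 1,4-dimethyl-2,6-dioxabicyclo[3.1.0]hex-3-ene (furan 2,3-epoxide, racemic) | CC1=COC2(C)OC12 | intermediate
13 | (2Z)-2-methyl-4-oxopent-2-enal | O=C/C(C)=C\C(C)=O | intermediate
14 | (1S,2S,5S,6R)-6-acetyl-5-(2-bromoprop-2-en-1-yl)-2-[(2R)-butan-2-yl]-1,3-dimethyl-4-{[tri(propan-2-yl)silyl]oxy}cyclohex-3-ene-1-carbaldehyde (CHO, sec-butyl, bromoallyl and acetyl all cis) | CC[C@@H](C)[C@@H]1[C@](C)(C=O)[C@H](C(C)=O)[C@H](CC(Br)=C)C(O[Si](C(C)C)(C(C)C)C(C)C)=C1C | intermediate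
15 | 1-{(1S,2S,5S,6R)-6-acetyl-5-(2-bromoprop-2-en-1-yl)-2-[(2R)-butan-2-yl]-1,3-dimethyl-4-{[tri(propan-2-yl)silyl]oxy}cyclohex-3-en-1-yl}-2-(trimethylsilyl)ethan-1-one | CC[C@@H](C)[C@@H]1[C@](C)(C(=O)C[Si](C)(C)C)[C@H](C(C)=O)[C@H](CC(Br)=C)C(O[Si](C(C)C)(C(C)C)C(C)C)=C1C | intermediate
16 | 1,1'-{(1S,2R,3S,6S)-3-(2-bromoprop-2-en-1-yl)-6-[(2R)-butan-2-yl]-1,5-dimethyl-4-{[tri(propan-2-yl)silyl]oxy}cyclohex-4-ene-1,2-diyl}di(ethan-1-one) | CC[C@@H](C)[C@@H]1[C@](C)(C(C)=O)[C@H](C(C)=O)[C@H](CC(Br)=C)C(O[Si](C(C)C)(C(C)C)C(C)C)=C1C | intermediate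
17 | 1-{(1R,2S,5S,6S)-5-(2-bromoprop-2-en-1-yl)-2-[(2R)-butan-2-yl]-1,3-dimethyl-6-(prop-1-en-2-yl)-4-{[tri(propan-2-yl)silyl]oxy}cyclohex-3-en-1-yl}ethan-1-one | CC[C@@H](C)[C@@H]1[C@](C)(C(C)=O)[C@H](C(C)=C)[C@H](CC(Br)=C)C(O[Si](C(C)C)(C(C)C)C(C)C)=C1C | intermediate
18 | lithium enolate of 17 (lithium 1-cyclohexenyl-ethen-1-olate, ring as in 17) | CC[C@@H](C)[C@@H]1[C@](C)(C([O-])=C)[C@H](C(C)=C)[C@H](CC(Br)=C)C(O[Si](C(C)C)(C(C)C)C(C)C)=C1C.[Li+] | intermediate
19 | 1-{(1R,2S,5S,6S)-5-(2-bromoprop-2-en-1-yl)-2-[(2R)-butan-2-yl]-1,3-dimethyl-6-(prop-1-en-2-yl)-4-{[tri(propan-2-yl)silyl]oxy}cyclohex-3-en-1-yl}-3-hydroxypropan-1-one | CC[C@@H](C)[C@@H]1[C@](C)(C(=O)CCO)[C@H](C(C)=C)[C@H](CC(Br)=C)C(O[Si](C(C)C)(C(C)C)C(C)C)=C1C | intermediate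
20 | silyloxy epoxide of 19 (oxirane across C1–C2, oxygen trans to the sec-butyl group, C1 O-silyl, C2 methyl) | CC[C@@H](C)[C@@H]1[C@](C)(C(=O)CCO)[C@H](C(C)=C)[C@H](CC(Br)=C)[C@@]2(O[Si](C(C)C)(C(C)C)C(C)C)O[C@@]12C | intermediate
21 | (2S,3R,4R,5S,6S)-6-(2-bromoprop-2-en-1-yl)-3-[(2R)-butan-2-yl]-2-hydroxy-4-(3-hydroxypropanoyl)-2,4-dimethyl-5-(prop-1-en-2-yl)cyclohexan-1-one | CC[C@@H](C)[C@@H]1[C@](C)(C(=O)CCO)[C@H](C(C)=C)[C@H](CC(Br)=C)C(=O)[C@@]1(C)O | intermediate
22 | (2S,3R,4R,4aR,5R,8aS)-3-[(2R)-butan-2-yl]-2-hydroxy-4-(3-hydroxypropanoyl)-2,4,5-trimethyl-7-methylideneoctahydronaphthalen-1(2H)-one (cis-fused) | CC[C@@H](C)[C@@H]1[C@](C)(C(=O)CCO)[C@@H]2[C@H](C)CC(=C)C[C@@H]2C(=O)[C@@]1(C)O | intermediate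
23 | (2S,3R,4R,4aR,5R,7R,8aS)-3-[(2R)-butan-2-yl]-2,7-dihydroxy-7-(hydroxymethyl)-4-(3-hydroxypropanoyl)-2,4,5-trimethyloctahydronaphthalen-1(2H)-one (CNP0112523.4) | CC[C@@H](C)[C@@H]1[C@](C)(C(=O)CCO)[C@@H]2[C@H](C)C[C@](O)(CO)C[C@@H]2C(=O)[C@@]1(C)O | target

**Step count**
Total: 12 steps. Longest linear sequence: 11 steps (1, 2, 3, 4, 6, 7, 8, 9, 10, 11, 12); step 5 is a one-step branch.

**Steps most likely to fail**

Step 6. This diene/dienophile pair is untested: the Z-keto-enal may isomerise to E on the Lewis acid, the silyl enol ether may add to the formyl carbon instead, and endo and facial control are assumed by analogy. The fallback sets out from diene 10 and replaces catalyst control by a thermal cycloaddition and a separation. Diene 10 and citraconic anhydride (CC1=CC(=O)OC1=O, PhMe, 80 °C) give the all-cis bicyclic anhydride F1, the nucleophilic diene terminus bonding to the unsubstituted alkene carbon for steric reasons. The two π-facial diastereomers form without control and are separated at this point. MeLi (1 equiv, −78 °C) opens the less hindered carbonyl to keto acid F2, Zn/CH2Br2/TiCl4 gives isopropenyl acid F3, and excess MeLi turns the carboxylate into the methyl ketone, which comes back to the route at 17.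

Step 11. The vinyl radical may be reduced before it cyclises, the 5-exo product may survive, or the final H transfer to C5 may be unselective.

Step 12. The conformation of ring B in 22 is uncertain, so osmylation may give the C7 epimer. The fallback sets out from 22 and uses a reagent with the complementary facial habit on methylenecyclohexanes. Buffered 3-chloroperbenzoic acid (NaHCO3, CH2Cl2, 0 °C, axial attack) gives spiro-epoxide F4, and hydrolytic opening at the CH2 terminus (HClO4 cat., THF/H2O) comes back to the route at 23.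

**Further compounds**
F1 | step 6 | 7-(2-bromoprop-2-en-1-yl)-4-[(2R)-butan-2-yl]-3a,5-dimethyl-6-{[tri(propan-2-yl)silyl]oxy}-3a,4,7,7a-tetrahydro-2-benzofuran-1,3-dione (anhydride ring, sec-butyl and bromoallyl all cis) | CC[C@@H](C)[C@@H]1[C@]2(C)C(=O)OC(=O)[C@@H]2[C@H](CC(Br)=C)C(O[Si](C(C)C)(C(C)C)C(C)C)=C1C
F2 | step 6 | (1S,2S,5S,6R)-6-acetyl-5-(2-bromoprop-2-en-1-yl)-2-[(2R)-butan-2-yl]-1,3-dimethyl-4-{[tri(propan-2-yl)silyl]oxy}cyclohex-3-ene-1-carboxylic acid | CC[C@@H](C)[C@@H]1[C@](C)(C(O)=O)[C@H](C(C)=O)[C@H](CC(Br)=C)C(O[Si](C(C)C)(C(C)C)C(C)C)=C1C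
F3 | step 6 | (1R,2S,5S,6S)-5-(2-bromoprop-2-en-1-yl)-2-[(2R)-butan-2-yl]-1,3-dimethyl-6-(prop-1-en-2-yl)-4-{[tri(propan-2-yl)silyl]oxy}cyclohex-3-ene-1-carboxylic acid | CC[C@@H](C)[C@@H]1[C@](C)(C(O)=O)[C@H](C(C)=C)[C@H](CC(Br)=C)C(O[Si](C(C)C)(C(C)C)C(C)C)=C1C
F4 | step 12 | spiro-oxirane of 22 at C7 (oxirane oxygen on the α face, CH2 on the β face) | CC[C@@H](C)[C@@H]1[C@](C)(C(=O)CCO)[C@@H]2[C@H](C)C[C@]3(CO3)C[C@@H]2C(=O)[C@@]1(C)O
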